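**Retrosynthetic overview**

1. Target 22 is the nine-fold O-demethylation product of 21; rings B, C and D are bought as aromatic rings, and ring A is the only ring formed, in the last-but-one step.
2. The strategy rests on ring A: a 2-butanoyl-4,4-dimethylcyclohexane-1,3,5-trione whose C6 carries the CH2 bridge to ring B. It is opened at the bond between the butanoyl-bearing carbon and the carbonyl carbon next to CMe2, which gives the open-chain 2,2-dimethyl-3,5,7-trioxo ester 20.
3. 20 comes from C-benzylation of the dioxolane-masked diketo ester 18, at its only 1,3-dicarbonyl CH2, with the trimer benzylic chloride 12, followed by ketal hydrolysis. The A–B bridge carbon therefore enters as an electrophile, and no strong base meets the three aryl ketones.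
4. 12 comes from the B–C dimer 5 (two molecules of ketone 3 plus formaldehyde), Friedel–Crafts benzylation with the ring D chloride 9, and chloromethylation. 18 comes from ethyl 3-oxohexanoate and methyl 2,2-dimethyl-3-oxobutanoate.

Key step: step 12

Remark on the chemistry: 19 and 20 are racemic at the chain methine, which becomes an enolic sp2 carbon in ring A, so the target has no stereocentre. Methyl 2,2-dimethyl-3-oxobutanoate, ethyl 3-oxohexanoate and 2,4,6-trimethoxytoluene are taken as purchasable.

**Route**

Step 1
Reactants: 1 1,3,5-trimethoxybenzene; 2 butanoyl chloride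
Product: 3 1-(2,4,6-trimethoxyphenyl)butan-1-one
Conditions: AlCl3 (1.1 equiv), CH2Cl2, 0 °C
Reagents that add atoms: none
Why: Friedel–Crafts acylation of the symmetric, strongly activated arene should stop after one acyl group because the ketone deactivates the ring, and the low temperature limits ortho-demethylation.

Step 2
Reactants: 3 1-(2,4,6-trimethoxyphenyl)butan-1-one (two molecules, used in about fivefold excess)
Product: 5 bis(3-butanoyl-2,4,6-trimethoxyphenyl)methane, via benzylic alcohol 4 (not isolated)
Conditions: (CH2O)n (0.2 equiv), H2SO4 (cat.), AcOH, 40 °C; excess 3 recovered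
Reagents that add atoms: formaldehyde (as paraformaldehyde), C=O
Why: Acid-catalysed hydroxymethylation followed by Friedel–Crafts benzylation of a second molecule is the standard formaldehyde condensation of trimethoxyarenes, and the excess of 3 should hold it at the dimer.

Step 3
Reactants: 6 2,4,6-trimethoxytoluene; 2 butanoyl chloride
Product: 7 1-(2,4,6-trimethoxy-3-methylphenyl)butan-1-one
Conditions: AlCl3 (1.1 equiv), CH2Cl2, 0 °C
Reagents that add atoms: none
Why: Friedel–Crafts acylation at one of the two equivalent free positions, each activated by two ortho and one para methoxy group, with the second position deactivated afterwards.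

Step 4
Reactants: 7 1-(2,4,6-trimethoxy-3-methylphenyl)butan-1-one
Product: 9 1-[3-(chloromethyl)-2,4,6-trimethoxy-5-methylphenyl]butan-1-one, via benzyl methyl ether 8 (not isolated)
Conditions: ClCH2OCH3 (excess), ZnCl2 (cat.), CH2Cl2, 0 °C to rt
Reagents that add atoms: chloromethyl methyl ether, COCCl
Why: Chloromethylation at the single remaining aromatic C–H, which lies meta to the twisted acyl group and between two methoxy groups, with excess reagent to outrun diarylmethane formation.

Step 5
Reactants: 9 ring D benzylic chloride; 5 B–C dimer (threefold excess)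
Product: 10 permethylated B–C–D trimer 1-[3-({3-butanoyl-5-[(3-butanoyl-2,4,6-trimethoxy-5-methylphenyl)methyl]-2,4,6-trimethoxyphenyl}methyl)-2,4,6-trimethoxyphenyl]butan-1-one
Conditions: ZnCl2 (cat.), CH2Cl2, rt; excess 5 recovered
Reagents that add atoms: none
Why: Friedel–Crafts benzylation by the readily ionised 2,4,6-trimethoxybenzyl chloride at one of the two equivalent free positions of 5, with mono-substitution favoured by the excess of 5 and the mild Lewis acid chosen to limit transbenzylation.

Step 6
Reactants: 10 permethylated B–C–D trimer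
Product: 12 trimer benzylic chloride (10 with CH2Cl in place of the ring B hydrogen), via trimer benzyl methyl ether 11 (not isolated)
Conditions: ClCH2OCH3 (excess), ZnCl2 (cat.), CH2Cl2, 0 °C to rt
Reagents that add atoms: chloromethyl methyl ether, COCCl
Why: Chloromethylation can occur only at the one aromatic C–H left in 10, on ring B.

Step 7
Reactants: 13 ethyl 3-oxohexanoate
Product: 14 ethyl 2-(2-propyl-1,3-dioxolan-2-yl)acetate
Conditions: HOCH2CH2OH, TsOH (cat.), toluene, reflux, Dean–Stark trap
Reagents that add atoms: ethylene glycol, OCCO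
Why: Acid-catalysed ketalisation of the ketone of a β-keto ester with azeotropic removal of water, which masks the future butanoyl carbonyl.

Step 8
Reactants: 14 ethyl 2-(2-propyl-1,3-dioxolan-2-yl)acetate
Product: 15 N-methoxy-N-methyl-2-(2-propyl-1,3-dioxolan-2-yl)acetamide
Conditions: MeNHOMe·HCl, i-PrMgCl, THF, −20 °C
Reagents that add atoms: N,O-dimethylhydroxylamine hydrochloride, CNOC.Cl
Why: Aminolysis of the ester by the magnesium amide gives the Weinreb amide at low temperature, where the weakly basic amide should not open the β-ketal by elimination.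

Step 9
Reactants: 16 methyl 2,2-dimethyl-3-oxobutanoate; 15 the Weinreb amide
Product: 18 methyl 2,2-dimethyl-3,5-dioxo-6-(2-propyl-1,3-dioxolan-2-yl)hexanoate, via lithium enolate 17 (not isolated)
Conditions: LiN(i-Pr)2 (LDA), THF, −78 °C; then 15, −78 °C to rt; aq. NH4Cl
Reagents that add atoms: none
Why: The acetyl CH3 is the only enolisable position of 16, and Claisen-type acylation of this pinacolone-like enolate by the Weinreb amide gives a chelated tetrahedral adduct that releases the 1,3-diketone only on work-up.

Step 10
Reactants: 18 the masked diketo ester; 12 trimer benzylic chloride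
Product: 19 racemic methyl 4-(arylmethyl)-2,2-dimethyl-3,5-dioxo-6-(2-propyl-1,3-dioxolan-2-yl)hexanoate (aryl = ring B of the permethylated trimer)
Conditions: K2CO3, acetone, reflux
Reagents that add atoms: none
Why: C-alkylation of a 1,3-diketone potassium enolate with a benzylic halide; K2CO3 deprotonates only C4 of 18, and the new stereocentre forms without control as the racemate, which is harmless because it is lost in step 12.

Step 11
Reactants: 19 the benzylated ketal
Product: 20 racemic methyl 4-(arylmethyl)-2,2-dimethyl-3,5,7-trioxodecanoate (the triketo ester precursor)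
Conditions: 1 M aq. HCl, THF, rt
Reagents that add atoms: water, O
Why: Acid-catalysed hydrolysis of the dioxolane in a dilute aqueous medium, where water should capture the oxocarbenium ion faster than dehydrative closure to a pyranone can occur.

Step 12
Reactants: 20 the triketo ester
Product: 21 nona-O-methyl target (ring A free, rings B–D as trimethyl ethers)
Conditions: NaOMe (4 equiv), MeOH, reflux; then 1 M aq. HCl
Reagents that add atoms: none
Why: Methoxide deprotonates C6, the methylene between the C5 and C7 ketones and the most acidic carbon of 20, and this enolate adds to the C1 ester carbonyl; loss of methoxide and deprotonation of the new β-triketone give the sodium salt of 21. The closest known reaction type is the Claisen-mode (Dieckmann-type) cyclisation of 3,5,7-triketo esters to 2-acylcyclohexane-1,3,5-triones and acylphloroglucinols. Ring A closes by a 6-exo-trig attack of C6 on C1 (ring atoms C1–C6), helped by the gem-dimethyl group at C2. No stereocentre is formed, and the C4 methine of racemic 20 becomes an sp2 enol carbon, so both enantiomers converge on achiral 21. The step needs C-acylation by C6 to win over O-acylation to the six-membered enol lactone, over methanolysis at the C3 ketone and over aldol attack from C8: lactone formation is reversible in NaOMe/MeOH whereas the carbocycle is drained as its strongly acidic trione enolate, the C5–C7 enolate leaves the C3–C4 bond without a good leaving group, and C8 and the aryl ketone α-carbons are not deprotonated to a useful extent by methoxide. The nine methyl ethers keep rings B–D from forming quinone methides, so the methylene bridges should not scramble in base.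

Step 13
Reactants: 21 nona-O-methyl target
Product: 22 CNP0246352.0 (target)
Conditions: BBr3 (excess), CH2Cl2, −78 °C to 0 °C; then H2O
Reagents that add atoms: none
Why: Lewis acid cleavage of aryl methyl ethers by BBr3, helped for six of the nine ethers by chelation to the neighbouring butanoyl carbonyl, should free all phenols at low temperature while ring A sits as its boron chelate.

**Compound list**

1 | 1,3,5-trimethoxybenzene | COc1cc(OC)cc(OC)c1 | starting material
2 | butanoyl chloride | CCCC(=O)Cl | starting material
3 | 1-(2,4,6-trimethoxyphenyl)butan-1-one | CCCC(=O)c1c(OC)cc(OC)cc1OC | intermediate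
4 | 1-[3-(hydroxymethyl)-2,4,6-trimethoxyphenyl]butan-1-one (benzylic alcohol, not isolated) | CCCC(=O)c1c(OC)cc(OC)c(CO)c1OC | intermediate
5 | bis(3-butanoyl-2,4,6-trimethoxyphenyl)methane (B–C dimer) | CCCC(=O)c1c(OC)cc(OC)c(Cc2c(OC)cc(OC)c(C(=O)CCC)c2OC)c1OC | intermediate
6 | 2,4,6-trimethoxytoluene | Cc1c(OC)cc(OC)cc1OC | starting material
7 | 1-(2,4,6-trimethoxy-3-methylphenyl)butan-1-one | CCCC(=O)c1c(OC)c(C)c(OC)cc1OC | intermediate
8 | 1-[2,4,6-trimethoxy-3-(methoxymethyl)-5-methylphenyl]butan-1-one (benzyl methyl ether, not isolated) | CCCC(=O)c1c(OC)c(C)c(OC)c(COC)c1OC | intermediate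
9 | 1-[3-(chloromethyl)-2,4,6-trimethoxy-5-methylphenyl]butan-1-one (ring D chloride) | CCCC(=O)c1c(OC)c(C)c(OC)c(CCl)c1OC | intermediate
10 | permethylated B–C–D trimer with one free position on ring B | CCCC(=O)c1c(OC)cc(OC)c(Cc2c(OC)c(Cc3c(OC)c(C)c(OC)c(C(=O)CCC)c3OC)c(OC)c(C(=O)CCC)c2OC)c1OC | intermediate
11 | trimer benzyl methyl ether (ring B CH2OCH3, not isolated) | COCc1c(OC)c(Cc2c(OC)c(Cc3c(OC)c(C)c(OC)c(C(=O)CCC)c3OC)c(OC)c(C(=O)CCC)c2OC)c(OC)c(C(=O)CCC)c1OC | intermediate
12 | trimer benzylic chloride (ring B CH2Cl) | ClCc1c(OC)c(Cc2c(OC)c(Cc3c(OC)c(C)c(OC)c(C(=O)CCC)c3OC)c(OC)c(C(=O)CCC)c2OC)c(OC)c(C(=O)CCC)c1OC | intermediate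
13 | ethyl 3-oxohexanoate | CCCC(=O)CC(=O)OCC | starting material
14 | ethyl 2-(2-propyl-1,3-dioxolan-2-yl)acetate | CCCC1(CC(=O)OCC)OCCO1 | intermediate
15 | N-methoxy-N-methyl-2-(2-propyl-1,3-dioxolan-2-yl)acetamide | CCCC1(CC(=O)N(C)OC)OCCO1 | intermediate
16 | methyl 2,2-dimethyl-3-oxobutanoate | CC(=O)C(C)(C)C(=O)OC | starting material
17 | lithium enolate of 16 (lithium 4-methoxy-3,3-dimethyl-4-oxobut-1-en-2-olate, not isolated) | [Li+].C=C([O-])C(C)(C)C(=O)OC | intermediate
18 | methyl 2,2-dimethyl-3,5-dioxo-6-(2-propyl-1,3-dioxolan-2-yl)hexanoate | CCCC1(CC(=O)CC(=O)C(C)(C)C(=O)OC)OCCO1 | intermediate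
19 | racemic methyl 4-(arylmethyl)-2,2-dimethyl-3,5-dioxo-6-(2-propyl-1,3-dioxolan-2-yl)hexanoate, aryl = trimer ring B | CCCC1(CC(=O)C(Cc2c(OC)c(Cc3c(OC)c(Cc4c(OC)c(C)c(OC)c(C(=O)CCC)c4OC)c(OC)c(C(=O)CCC)c3OC)c(OC)c(C(=O)CCC)c2OC)C(=O)C(C)(C)C(=O)OC)OCCO1 | intermediate
20 | racemic methyl 4-(arylmethyl)-2,2-dimethyl-3,5,7-trioxodecanoate, aryl = trimer ring B (key-step precursor) | CCCC(=O)CC(=O)C(Cc1c(OC)c(Cc2c(OC)c(Cc3c(OC)c(C)c(OC)c(C(=O)CCC)c3OC)c(OC)c(C(=O)CCC)c2OC)c(OC)c(C(=O)CCC)c1OC)C(=O)C(C)(C)C(=O)OC | intermediate
21 | nona-O-methyl target (key-step product) | CCCC(=O)C1=C(O)C(C)(C)C(O)=C(Cc2c(OC)c(Cc3c(OC)c(Cc4c(OC)c(C)c(OC)c(C(=O)CCC)c4OC)c(OC)c(C(=O)CCC)c3OC)c(OC)c(C(=O)CCC)c2OC)C1=O | intermediate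
22 | CNP0246352.0 | CCCC(=O)C1=C(O)C(C)(C)C(O)=C(Cc2c(O)c(Cc3c(O)c(Cc4c(O)c(C)c(O)c(C(=O)CCC)c4O)c(O)c(C(=O)CCC)c3O)c(O)c(C(=O)CCC)c2O)C1=O | target

**Step count**

Total: 13 steps. Longest linear sequence: 8 steps (steps 1, 2, 5, 6, 10, 11, 12, 13).

**Steps most likely to fail**

Step 12 (ring closure). The pivalate-like ester may resist attack, so that methanolysis at the C3 ketone or an aldol closure from the propyl side consumes the chain before ring A forms. The fallback builds ring A first and attaches it by its nucleophilic carbon. It sets out from 3 and 12 and comes back at 21. Ketone 3 is demethylated with BBr3 (CH2Cl2) to 1-(2,4,6-trihydroxyphenyl)butan-1-one F1. Geminal C-methylation of F1 with MeI and NaOMe in MeOH, the classical entry to acylfilicinic acids, should give 2-butanoyl-3,5-dihydroxy-4,4-dimethylcyclohexa-2,5-dien-1-one F2. C-benzylation of F2 at its free ring carbon with chloride 12 (K2CO3, acetone) should then give 21.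

Step 13 (global demethylation). The strong Lewis acid may cleave or transfer the methylene bridges, and the three ethers that have no neighbouring carbonyl may be cleaved incompletely. The fallback splits the deprotection into two mechanistically different stages. It sets out from 21 and comes back at 22. BCl3 (CH2Cl2, 0 °C) should remove only the six chelation-activated methyl groups ortho to the butanoyl groups, giving the tri-O-methyl compound F3. The remaining three ethers, each para to a butanoyl group, would then be cleaved by SN2 attack at methyl with NaSEt in DMF at about 120 °C, which avoids acid altogether.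

Step 11 (ketal hydrolysis). The oxocarbenium ion or the freed 1,3,5-triketone may cyclise and dehydrate to a 4-pyranone under acid. The fallback unmasks the butanoyl carbonyl by oxidation instead of hydrolysis. It sets out from 16 and 12 and comes back at 20. The lithium enolate of 16 is acetylated with N-methoxy-N-methylacetamide to methyl 2,2-dimethyl-3,5-dioxohexanoate F4. The dianion of F4 (LDA, 2 equiv, THF, −78 °C) undergoes aldol addition to butanal at its terminal carbon, giving racemic methyl 7-hydroxy-2,2-dimethyl-3,5-dioxodecanoate F5. C-benzylation of F5 with 12 (K2CO3, acetone) gives the hydroxy diketo ester F6 as a diastereomer mixture. Oxidation of F6 with Dess–Martin periodinane (NaHCO3, CH2Cl2) should give 20 under buffered, non-acidic conditions.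

**Further compounds**

F1 | step 12 | 1-(2,4,6-trihydroxyphenyl)butan-1-one | CCCC(=O)c1c(O)cc(O)cc1O
F2 | step 12 | 2-butanoyl-3,5-dihydroxy-4,4-dimethylcyclohexa-2,5-dien-1-one (butyrylfilicinic acid) | CCCC(=O)C1=C(O)C(C)(C)C(O)=CC1=O
F3 | step 13 | tri-O-methyl target (one methoxy group left on each of rings B, C and D, para to the butanoyl group) | CCCC(=O)C1=C(O)C(C)(C)C(O)=C(Cc2c(OC)c(Cc3c(OC)c(Cc4c(OC)c(C)c(O)c(C(=O)CCC)c4O)c(O)c(C(=O)CCC)c3O)c(O)c(C(=O)CCC)c2O)C1=O
F4 | step 11 | methyl 2,2-dimethyl-3,5-dioxohexanoate | CC(=O)CC(=O)C(C)(C)C(=O)OC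
F5 | step 11 | racemic methyl 7-hydroxy-2,2-dimethyl-3,5-dioxodecanoate | CCCC(O)CC(=O)CC(=O)C(C)(C)C(=O)OC
F6 | step 11 | methyl 4-(arylmethyl)-7-hydroxy-2,2-dimethyl-3,5-dioxodecanoate, aryl = trimer ring B, diastereomer mixture | CCCC(O)CC(=O)C(Cc1c(OC)c(Cc2c(OC)c(Cc3c(OC)c(C)c(OC)c(C(=O)CCC)c3OC)c(OC)c(C(=O)CCC)c2OC)c(OC)c(C(=O)CCC)c1OC)C(=O)C(C)(C)C(=O)OC
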